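The route rests on cutting the C4–C4a bond of the flavanone half. C4a sits in ring A between the oxygen-bearing carbons C5 and C8a. The open form is therefore a 3,5-dimethoxyphenyl ether at O1 with two interchangeable carbons next to O1, each also flanked by one methoxy group and lying para to the second. A mild intramolecular Friedel–Crafts acylation joins one of them to the acyl carbon. This closes ring C and completes the biflavonoid skeleton, while C2, set earlier by ketone hydrogenation and Mitsunobu inversion, is left alone. The precursor is an (S)-3-aryl-3-(3,5-dimethoxyphenoxy)propanoic acid whose aryl group already bears the C8''-linked flavone and a cation-discouraging 4'-acetate.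

Key step: step 11

Locants: unprimed = flavanone rings A and C; single prime = ring B; double prime = flavone chromenone; triple prime = its anisyl ring.
Assumption: the C3'–C8'' axis is taken to rotate freely at room temperature (the target has no axial descriptor), so C2 is the only stereogenic element to control.
Stereochemical check: C2 of the target is (S) (O1 > C1' > C3 > H). The carbinol before the inversion must therefore be (R). For an aroylacetate this calls for the (S)-configured BINAP ligand.

Step 1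
Reactants: 1 acacetin
Product: 2 5,7-dimethoxy-2-(4-methoxyphenyl)-4H-chromen-4-one (acacetin dimethyl ether)
Conditions: MeI (5 equiv), K2CO3 (5 equiv), DMF, 45 °C
Reagents that add atoms: iodomethane, CI
Why: Williamson ether synthesis, in which excess iodomethane in a warm dipolar solvent also captures the hydrogen-bonded 5''-OH and gives the 5'',7''-dialkoxy pattern that steers the next halogenation to C8''.

Step 2
Reactants: 2 5,7-dimethoxy-2-(4-methoxyphenyl)-4H-chromen-4-one
Product: 3 8-iodo-5,7-dimethoxy-2-(4-methoxyphenyl)-4H-chromen-4-one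
Conditions: NIS (1.1 equiv), TFA (1 equiv), MeCN/CH2Cl2, rt, dark
Reagents that add atoms: N-iodosuccinimide, O=C1CCC(=O)N1I
Why: Electrophilic aromatic iodination, in which the acid-activated N-iodoimide should attack C8'', the usual halogenation site of 5,7-dialkoxyflavones, rather than C6'' wedged between two methoxy groups, the enone carbon C3'' or the acceptor-conjugated anisyl ring.

Step 3
Reactants: 4 methyl 3-bromo-4-hydroxybenzoate
Product: 5 methyl 4-(benzyloxy)-3-bromobenzoate
Conditions: BnBr (1.1 equiv), K2CO3 (1.5 equiv), acetone, reflux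
Reagents that add atoms: benzyl bromide, BrCc1ccccc1
Why: Williamson ether synthesis; the benzyl ether is small enough for the later hindered coupling, inert to enolates, ruthenium hydrogenation and palladium coupling, and leaves under neutral hydrogenolysis.

Step 4
Reactants: 5 methyl 4-(benzyloxy)-3-bromobenzoate; 6 tert-butyl acetate
Product: 8 tert-butyl 3-[4-(benzyloxy)-3-bromophenyl]-3-oxopropanoate, via lithium enolate of tert-butyl acetate 7 (not isolated)
Conditions: 6 (3.2 equiv), LiN(iPr)2 (3.1 equiv), THF, −78 °C; then 5, −78 → 0 °C; aq NH4Cl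
Reagents that add atoms: none
Why: Crossed Claisen condensation, in which the preformed enolate 7 is acylated by the methyl ester, surplus enolate deprotonates the β-ketoester as it forms and drives the equilibrium, and no free amide base is left to metalate the bromoarene.

Step 5
Reactants: 8 tert-butyl 3-[4-(benzyloxy)-3-bromophenyl]-3-oxopropanoate
Product: 9 tert-butyl (3R)-3-[4-(benzyloxy)-3-bromophenyl]-3-hydroxypropanoate
Conditions: H2 (10 bar), RuCl2[(S)-BINAP](dmf)n (1 mol %), degassed EtOH, 50 °C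
Reagents that add atoms: none
Why: Noyori asymmetric hydrogenation of a β-ketoester, in which chelation of ketone and ester oxygens to the divalent ruthenium hydride fixes the face of hydride transfer, so that the (S)-BINAP ligand (the controlling element) should deliver the (R)-carbinol of an aroylacetate without touching aryl bromide, benzyl ether or tert-butyl ester.

Step 6
Reactants: 9 tert-butyl (3R)-3-[4-(benzyloxy)-3-bromophenyl]-3-hydroxypropanoate
Product: 10 tert-butyl (3R)-3-[4-(benzyloxy)-3-(4,4,5,5-tetramethyl-1,3,2-dioxaborolan-2-yl)phenyl]-3-hydroxypropanoate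
Conditions: B2pin2 (1.3 equiv), Pd(dppf)Cl2 (5 mol %), KOAc (3 equiv), 1,4-dioxane, 90 °C
Reagents that add atoms: bis(pinacolato)diboron, CC1(C)OB(OC1(C)C)B1OC(C)(C)C(C)(C)O1
Why: Miyaura borylation, in which the weak base KOAc enables transmetalation from the diboron without deprotonating the carbinol or the ester α-position, so the stereocentre is not at risk.

Step 7
Reactants: 3 8-iodo-5,7-dimethoxy-2-(4-methoxyphenyl)-4H-chromen-4-one; 10 tert-butyl (3R)-3-[4-(benzyloxy)-3-(4,4,5,5-tetramethyl-1,3,2-dioxaborolan-2-yl)phenyl]-3-hydroxypropanoate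
Product: 11 tert-butyl (3R)-3-{4-(benzyloxy)-3-[5,7-dimethoxy-2-(4-methoxyphenyl)-4-oxo-4H-chromen-8-yl]phenyl}-3-hydroxypropanoate
Conditions: Pd(OAc)2 (5 mol %), SPhos (10 mol %), K3PO4 (3 equiv), 1,4-dioxane/H2O (5:1), 85 °C
Reagents that add atoms: none
Why: Suzuki–Miyaura coupling, in which a bulky electron-rich biaryl phosphine is chosen for the triply ortho-substituted C3'–C8'' bond and the phosphate base is too weak to cause retro-aldol cleavage, dehydration or hydrolysis of the β-hydroxy tert-butyl ester.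

Step 8
Reactants: 11 tert-butyl (3R)-3-{4-(benzyloxy)-3-[5,7-dimethoxy-2-(4-methoxyphenyl)-4-oxo-4H-chromen-8-yl]phenyl}-3-hydroxypropanoate
Product: 13 tert-butyl (3R)-3-{4-acetoxy-3-[5,7-dimethoxy-2-(4-methoxyphenyl)-4-oxo-4H-chromen-8-yl]phenyl}-3-hydroxypropanoate, via free 4'-phenol 12 (not isolated)
Conditions: H2 (1 atm), Pd/C (10 wt %), EtOAc/THF, rt; filter; then Ac2O (1.1 equiv), Et3N (1.5 equiv), 0 °C
Reagents that add atoms: acetic anhydride, CC(=O)OC(C)=O
Why: Neutral hydrogenolysis of an aryl benzyl ether outruns cleavage of the secondary benzylic alcohol and saturation of C2''=C3'', and amine-mediated O-acetylation without a nucleophilic catalyst takes the phenol far faster than the carbinol, so that ring B is already a poor cation stabiliser before the inversion and all later acidic steps.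

Step 9
Reactants: 13 tert-butyl (3R)-3-{4-acetoxy-3-[5,7-dimethoxy-2-(4-methoxyphenyl)-4-oxo-4H-chromen-8-yl]phenyl}-3-hydroxypropanoate; 14 3,5-dimethoxyphenol
Product: 15 tert-butyl (3S)-3-{4-acetoxy-3-[5,7-dimethoxy-2-(4-methoxyphenyl)-4-oxo-4H-chromen-8-yl]phenyl}-3-(3,5-dimethoxyphenoxy)propanoate
Conditions: 14 (1.5 equiv), PPh3 (1.6 equiv), DIAD (1.6 equiv, slow addition), toluene, 0 °C → rt
Reagents that add atoms: none
Why: Mitsunobu etherification, in which the carbinol oxygen becomes an alkoxyphosphonium leaving group that the aryloxide displaces in an SN2 step, turning (R) into (S) at the future C2, while the 4'-acetate disfavours ionisation and the tert-butyl ester keeps the C3 protons weakly acidic and so limits elimination to the cinnamate.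

Step 10
Reactants: 15 tert-butyl (3S)-3-{4-acetoxy-3-[5,7-dimethoxy-2-(4-methoxyphenyl)-4-oxo-4H-chromen-8-yl]phenyl}-3-(3,5-dimethoxyphenoxy)propanoate
Product: 16 (3S)-3-{4-acetoxy-3-[5,7-dimethoxy-2-(4-methoxyphenyl)-4-oxo-4H-chromen-8-yl]phenyl}-3-(3,5-dimethoxyphenoxy)propanoic acid
Conditions: TFA/CH2Cl2 (1:4), 0 °C → rt; evaporate with toluene
Reagents that add atoms: none
Why: Acid-catalysed alkyl–oxygen cleavage of a tert-butyl ester avoids the hydroxide that would expel the aryloxide by E1cB elimination and strip the acetate, and tert-butylation of ring A is sterically costly because each of its free carbons lies between two oxygen substituents.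

Step 11
Reactants: 16 (3S)-3-{4-acetoxy-3-[5,7-dimethoxy-2-(4-methoxyphenyl)-4-oxo-4H-chromen-8-yl]phenyl}-3-(3,5-dimethoxyphenoxy)propanoic acid
Product: 18 4'-O-acetyl-5,5''-di-O-methyl derivative of the target, via mixed carboxylic trifluoroacetic anhydride 17 (not isolated)
Conditions: (CF3CO)2O (3 equiv), CH2Cl2, 0 °C; cold aq NaHCO3
Reagents that add atoms: none
Why: The anhydride converts the carboxyl group of 16 to the mixed anhydride 17, whose acyl carbon C4 (as such or as the acylium ion) is attacked by a ring A carbon next to O1, and loss of a proton and of trifluoroacetate leaves the aryl ketone. This is an intramolecular Friedel–Crafts acylation of the kind long used to turn 3-aryloxypropanoic acids, enantioenriched 3-aryl members included, into chroman-4-ones. Ring C closes in a 6-exo-trig mode at the anhydride carbonyl (6-exo-dig if the free acylium ion reacts), with the attacking arene C=C bond inside the new ring. No stereocentre is made, and C2 should keep its (S) configuration because none of its four bonds takes part and no enolate, chalcone or quinone methide lies on the path. Site selectivity is not an issue: the two carbons next to O1 interchange by rotation about the O1–aryl bond, the carbon para to O1 cannot reach C4, and C6'' of the flavone is deactivated by its acid-complexed C4'' carbonyl. The selectivity that matters is acylation over heterolysis of the benzylic C2–O1 bond and over trifluoroacetylation of ring A, and it is secured by the 4'-acetate, which lowers the donor power of ring B to about that of plain phenyl, by the withdrawing meta flavonyl group, and by the triply activated nucleophile, which lets the closure run at 0 °C with a small excess of anhydride.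

Step 12
Reactants: 18 4'-O-acetyl-5,5''-di-O-methyl derivative of the target
Product: 19 4'-O-acetyl derivative of the target
Conditions: BCl3 (1 M in CH2Cl2, 5 equiv), CH2Cl2, −78 → 0 °C; then H2O, 0 °C
Reagents that add atoms: none
Why: Chelation-directed Lewis acid ether cleavage, in which BCl3 bridges each C4 or C4'' carbonyl and its peri methoxy oxygen so that chloride removes only those two methyl groups, while the 7-, 7''- and 4'''-methoxy groups lack the chelate and the still acetylated ring B keeps C2–O1 from ionising.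

Step 13
Reactants: 19 4'-O-acetyl derivative of the target
Product: 20 target
Conditions: NH4OAc (10 equiv), MeOH/THF/H2O (8:2:1), rt
Reagents that add atoms: none
Why: Ammonium acetate-buffered transesterification of an aryl acetate, in which the aryl ester is the most electrophilic group left and the near-neutral medium avoids the phenoxide-driven ring opening to the chalcone by which 4'-hydroxyflavanones lose configuration at C2.

Compound list
1 | acacetin | COc1ccc(-c2cc(=O)c3c(O)cc(O)cc3o2)cc1 | starting material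
2 | 5,7-dimethoxy-2-(4-methoxyphenyl)-4H-chromen-4-one | COc1ccc(-c2cc(=O)c3c(OC)cc(OC)cc3o2)cc1 | intermediate
3 | 8-iodo-5,7-dimethoxy-2-(4-methoxyphenyl)-4H-chromen-4-one | COc1ccc(-c2cc(=O)c3c(OC)cc(OC)c(I)c3o2)cc1 | intermediate
4 | methyl 3-bromo-4-hydroxybenzoate | COC(=O)c1ccc(O)c(Br)c1 | starting material
5 | methyl 4-(benzyloxy)-3-bromobenzoate | COC(=O)c1ccc(OCc2ccccc2)c(Br)c1 | intermediate
6 | tert-butyl acetate | CC(=O)OC(C)(C)C | starting material
7 | lithium enolate of tert-butyl acetate | [Li]OC(=C)OC(C)(C)C | intermediate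
8 | tert-butyl 3-[4-(benzyloxy)-3-bromophenyl]-3-oxopropanoate | CC(C)(C)OC(=O)CC(=O)c1ccc(OCc2ccccc2)c(Br)c1 | intermediate
9 | tert-butyl (3R)-3-[4-(benzyloxy)-3-bromophenyl]-3-hydroxypropanoate | CC(C)(C)OC(=O)C[C@@H](O)c1ccc(OCc2ccccc2)c(Br)c1 | intermediate
10 | tert-butyl (3R)-3-[4-(benzyloxy)-3-(4,4,5,5-tetramethyl-1,3,2-dioxaborolan-2-yl)phenyl]-3-hydroxypropanoate | CC(C)(C)OC(=O)C[C@@H](O)c1ccc(OCc2ccccc2)c(B2OC(C)(C)C(C)(C)O2)c1 | intermediate
11 | tert-butyl (3R)-3-{4-(benzyloxy)-3-[5,7-dimethoxy-2-(4-methoxyphenyl)-4-oxo-4H-chromen-8-yl]phenyl}-3-hydroxypropanoate | COc1ccc(-c2cc(=O)c3c(OC)cc(OC)c(-c4cc([C@H](O)CC(=O)OC(C)(C)C)ccc4OCc5ccccc5)c3o2)cc1 | intermediate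
12 | tert-butyl (3R)-3-{3-[5,7-dimethoxy-2-(4-methoxyphenyl)-4-oxo-4H-chromen-8-yl]-4-hydroxyphenyl}-3-hydroxypropanoate | COc1ccc(-c2cc(=O)c3c(OC)cc(OC)c(-c4cc([C@H](O)CC(=O)OC(C)(C)C)ccc4O)c3o2)cc1 | intermediate
13 | tert-butyl (3R)-3-{4-acetoxy-3-[5,7-dimethoxy-2-(4-methoxyphenyl)-4-oxo-4H-chromen-8-yl]phenyl}-3-hydroxypropanoate | COc1ccc(-c2cc(=O)c3c(OC)cc(OC)c(-c4cc([C@H](O)CC(=O)OC(C)(C)C)ccc4OC(C)=O)c3o2)cc1 | intermediate
14 | 3,5-dimethoxyphenol | COc1cc(O)cc(OC)c1 | starting material
15 | tert-butyl (3S)-3-{4-acetoxy-3-[5,7-dimethoxy-2-(4-methoxyphenyl)-4-oxo-4H-chromen-8-yl]phenyl}-3-(3,5-dimethoxyphenoxy)propanoate | COc1ccc(-c2cc(=O)c3c(OC)cc(OC)c(-c4cc([C@@H](Oc5cc(OC)cc(OC)c5)CC(=O)OC(C)(C)C)ccc4OC(C)=O)c3o2)cc1 | intermediate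
16 | (3S)-3-{4-acetoxy-3-[5,7-dimethoxy-2-(4-methoxyphenyl)-4-oxo-4H-chromen-8-yl]phenyl}-3-(3,5-dimethoxyphenoxy)propanoic acid | COc1ccc(-c2cc(=O)c3c(OC)cc(OC)c(-c4cc([C@@H](Oc5cc(OC)cc(OC)c5)CC(=O)O)ccc4OC(C)=O)c3o2)cc1 | intermediate
17 | mixed anhydride of 16 and trifluoroacetic acid | COc1ccc(-c2cc(=O)c3c(OC)cc(OC)c(-c4cc([C@@H](Oc5cc(OC)cc(OC)c5)CC(=O)OC(=O)C(F)(F)F)ccc4OC(C)=O)c3o2)cc1 | intermediate
18 | 4'-O-acetyl-5,5''-di-O-methyl derivative of the target | COc1ccc(-c2cc(=O)c3c(OC)cc(OC)c(-c4cc([C@@H]5CC(=O)c6c(OC)cc(OC)cc6O5)ccc4OC(C)=O)c3o2)cc1 | intermediate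
19 | 4'-O-acetyl derivative of the target | COc1ccc(-c2cc(=O)c3c(O)cc(OC)c(-c4cc([C@@H]5CC(=O)c6c(O)cc(OC)cc6O5)ccc4OC(C)=O)c3o2)cc1 | intermediate
20 | target | COc1ccc(-c2cc(=O)c3c(O)cc(OC)c(-c4cc([C@@H]5CC(=O)c6c(O)cc(OC)cc6O5)ccc4O)c3o2)cc1 | target

Total step count: 13.
Longest linear sequence: 11 steps (4 → 20, steps 3 to 13).

Steps most likely to fail

**Step 11 (key step).** Acid-induced heterolysis of the benzylic C2–O1 bond could erode the configuration or expel the phenol. A trifluoroacetyl group could also be transferred to ring A ahead of ring closure. The fallback leaves the Brønsted-acid, mixed-anhydride manifold. It sets out from 16, which 1-chloro-N,N,2-trimethylprop-1-en-1-amine (CH2Cl2, 0 °C, neutral) should convert to the (S)-acid chloride F1. SnCl4 (2.5 equiv, CH2Cl2, −78 °C) should then close ring C as a classical acyl chloride Friedel–Crafts acylation. No competing acyl donor is present, and one equivalent of HCl at low temperature is the only protic acid. The fallback comes back to the route at 18.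

**Step 9.** The activated carbinol could undergo β-elimination toward the cinnamate, helped by the ester next to C3, or ionise partly before substitution. The fallback removes the cause by carrying C4 as a protected primary alcohol, and it sets out from 9.
- LiAlH4 (THF, 0 °C) should give the (R)-1,3-diol F2, and TBSCl/imidazole (CH2Cl2, 0 °C) its primary silyl ether F3.
- The conditions of step 6 should give the pinacol boronate F4, and those of step 7 with 3 the biaryl carbinol F5.
- Hydrogenolysis to the phenol F6 and acetylation, both as in step 8, lead to the acetate F7.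
- Mitsunobu etherification with 14, a well-behaved reaction of 1-aryl-3-silyloxypropan-1-ols, should give the (S)-aryl ether F8.
- HF·pyridine (THF, 0 °C) frees the primary alcohol F9.
- TEMPO-catalysed oxidation (TEMPO, NaClO2, cat. NaOCl, pH 6.7 phosphate buffer/MeCN) takes it to the acid.

The route is rejoined at 16, and step 10 is then not needed.

**Step 7.** Transmetalation at the doubly flanked C8'' may be slow, so that protodeboronation of the boronate or reduction of the iodide overtakes coupling. Heat and base cannot be raised freely while the β-hydroxy ester is on board. The fallback makes the biaryl bond before the sensitive side chain exists, and it sets out from 5 and 3.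
- Miyaura borylation of 5 gives the benzoate boronate F10.
- F10 tolerates forcing Suzuki–Miyaura conditions with 3 (Pd(OAc)2, SPhos, K3PO4, toluene/H2O, 110 °C) and should give the biaryl methyl ester F11.
- LiOH (THF/MeOH/H2O, 40 °C) gives the biaryl acid F12.
- 1,1'-Carbonyldiimidazole and then Mg(O2CCH2CO2tBu)2 (THF, rt) give the biaryl β-ketoester F13 by decarboxylative malonate acylation.
- Hydrogenation as in step 5 (CH2Cl2/EtOH for solubility) returns to the route at 11.

Further compounds
F1 | step 11 | (3S)-3-{4-acetoxy-3-[5,7-dimethoxy-2-(4-methoxyphenyl)-4-oxo-4H-chromen-8-yl]phenyl}-3-(3,5-dimethoxyphenoxy)propanoyl chloride | COc1ccc(-c2cc(=O)c3c(OC)cc(OC)c(-c4cc([C@@H](Oc5cc(OC)cc(OC)c5)CC(=O)Cl)ccc4OC(C)=O)c3o2)cc1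
F2 | step 9 | (1R)-1-[4-(benzyloxy)-3-bromophenyl]propane-1,3-diol | OCC[C@@H](O)c1ccc(OCc2ccccc2)c(Br)c1
F3 | step 9 | (1R)-1-[4-(benzyloxy)-3-bromophenyl]-3-[(tert-butyldimethylsilyl)oxy]propan-1-ol | CC(C)(C)[Si](C)(C)OCC[C@@H](O)c1ccc(OCc2ccccc2)c(Br)c1
F4 | step 9 | (1R)-1-[4-(benzyloxy)-3-(4,4,5,5-tetramethyl-1,3,2-dioxaborolan-2-yl)phenyl]-3-[(tert-butyldimethylsilyl)oxy]propan-1-ol | CC(C)(C)[Si](C)(C)OCC[C@@H](O)c1ccc(OCc2ccccc2)c(B2OC(C)(C)C(C)(C)O2)c1
F5 | step 9 | 8-{2-(benzyloxy)-5-[(1R)-3-[(tert-butyldimethylsilyl)oxy]-1-hydroxypropyl]phenyl}-5,7-dimethoxy-2-(4-methoxyphenyl)-4H-chromen-4-one | COc1ccc(-c2cc(=O)c3c(OC)cc(OC)c(-c4cc([C@H](O)CCO[Si](C)(C)C(C)(C)C)ccc4OCc5ccccc5)c3o2)cc1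
F6 | step 9 | 8-{5-[(1R)-3-[(tert-butyldimethylsilyl)oxy]-1-hydroxypropyl]-2-hydroxyphenyl}-5,7-dimethoxy-2-(4-methoxyphenyl)-4H-chromen-4-one | COc1ccc(-c2cc(=O)c3c(OC)cc(OC)c(-c4cc([C@H](O)CCO[Si](C)(C)C(C)(C)C)ccc4O)c3o2)cc1
F7 | step 9 | 4-[(1R)-3-[(tert-butyldimethylsilyl)oxy]-1-hydroxypropyl]-2-[5,7-dimethoxy-2-(4-methoxyphenyl)-4-oxo-4H-chromen-8-yl]phenyl acetate | COc1ccc(-c2cc(=O)c3c(OC)cc(OC)c(-c4cc([C@H](O)CCO[Si](C)(C)C(C)(C)C)ccc4OC(C)=O)c3o2)cc1
F8 | step 9 | 4-[(1S)-3-[(tert-butyldimethylsilyl)oxy]-1-(3,5-dimethoxyphenoxy)propyl]-2-[5,7-dimethoxy-2-(4-methoxyphenyl)-4-oxo-4H-chromen-8-yl]phenyl acetate | COc1ccc(-c2cc(=O)c3c(OC)cc(OC)c(-c4cc([C@@H](Oc5cc(OC)cc(OC)c5)CCO[Si](C)(C)C(C)(C)C)ccc4OC(C)=O)c3o2)cc1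
F9 | step 9 | 4-[(1S)-1-(3,5-dimethoxyphenoxy)-3-hydroxypropyl]-2-[5,7-dimethoxy-2-(4-methoxyphenyl)-4-oxo-4H-chromen-8-yl]phenyl acetate | COc1ccc(-c2cc(=O)c3c(OC)cc(OC)c(-c4cc([C@@H](Oc5cc(OC)cc(OC)c5)CCO)ccc4OC(C)=O)c3o2)cc1
F10 | step 7 | methyl 4-(benzyloxy)-3-(4,4,5,5-tetramethyl-1,3,2-dioxaborolan-2-yl)benzoate | COC(=O)c1ccc(OCc2ccccc2)c(B2OC(C)(C)C(C)(C)O2)c1
F11 | step 7 | methyl 4-(benzyloxy)-3-[5,7-dimethoxy-2-(4-methoxyphenyl)-4-oxo-4H-chromen-8-yl]benzoate | COc1ccc(-c2cc(=O)c3c(OC)cc(OC)c(-c4cc(C(=O)OC)ccc4OCc5ccccc5)c3o2)cc1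
F12 | step 7 | 4-(benzyloxy)-3-[5,7-dimethoxy-2-(4-methoxyphenyl)-4-oxo-4H-chromen-8-yl]benzoic acid | COc1ccc(-c2cc(=O)c3c(OC)cc(OC)c(-c4cc(C(=O)O)ccc4OCc5ccccc5)c3o2)cc1
F13 | step 7 | tert-butyl 3-{4-(benzyloxy)-3-[5,7-dimethoxy-2-(4-methoxyphenyl)-4-oxo-4H-chromen-8-yl]phenyl}-3-oxopropanoate | COc1ccc(-c2cc(=O)c3c(OC)cc(OC)c(-c4cc(C(=O)CC(=O)OC(C)(C)C)ccc4OCc5ccccc5)c3o2)cc1
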